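The route rests on closing ring A (C1–C2–C3–C4–C4a–C8a) at the C3–C4 bond. Ring A holds an oxygen at C2 and an exocyclic methylene at C4; this 1,3-pair is the retron of a Conia-ene closure. A monovalent-gold catalyst lets the CH2 terminus of a C2 silyl enol ether attack the internal carbon of an ethynyl group on C4a. In one operation this closes ring A as a trans-decalin, writes the C4 methylene and unmasks a C2 ketone. The precursor is a trans-disubstituted cyclohexene (ring B). It is made by an acrylate-tethered intramolecular Diels–Alder reaction whose tether supplies C4, C4a and C5 and whose anchoring oxygen becomes the enol oxygen.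

Key step: step 12

Remark on numbering and abbreviations: octahydronaphthalene numbering is used. C1 bears the acrylic acid (Cα is its substituted alkene carbon), C2 the acyloxy group, C4 the methylene and C7 the CH2OH; C4a and C8a are the fusion carbons. Ring B is C4a–C5–C6–C7–C8–C8a. TBS = tert-butyldimethylsilyl, pin = pinacolato.
Remark on supply: chloroacetaldehyde is bought as its aqueous solution and is extracted and dried before use.

Step 1
Reactants: 1 2-bromoprop-2-en-1-ol
Product: 2 (2-bromoallyloxy)(tert-butyl)dimethylsilane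
Conditions: TBSCl, imidazole, CH2Cl2, 0 °C to rt
Reagents that add atoms: tert-butyldimethylsilyl chloride, C[Si](C)(Cl)C(C)(C)C
Why: Routine imidazole-assisted silyl ether formation that masks the future C7 hydroxymethyl oxygen; no stereocentre is involved.

Step 2
Reactants: 2 (2-bromoallyloxy)(tert-butyl)dimethylsilane; 3 acrolein
Product: 4 (2E)-4-[(TBSO)methyl]penta-2,4-dienal
Conditions: Pd(OAc)2 (5 mol %), n-Bu4NCl, NaHCO3, DMF, 40 °C
Reagents that add atoms: none
Why: Heck reaction under ligand-free phase-transfer conditions: the alkenyl-palladium species adds to the unsubstituted acrolein terminus and syn β-hydride elimination should give the E-enal, which puts the diene C6=C7–C8=C8a in place.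

Step 3
Reactants: 4 (2E)-4-[(TBSO)methyl]penta-2,4-dienal; 5 tert-butyl acrylate
Product: 6 racemic tert-butyl (4E)-3-hydroxy-2-methylidene-6-[(TBSO)methyl]hepta-4,6-dienoate
Conditions: DABCO, 1,4-dioxane/H2O 1:1, rt
Reagents that add atoms: none
Why: Morita–Baylis–Hillman reaction: the amine-derived acrylate enolate adds 1,2 to the aldehyde carbon (future C1) and joins it to Cα; the racemic carbinol is harmless because it is flattened in step 5.

Step 4
Reactants: 6 racemic Morita–Baylis–Hillman alcohol
Product: 7 racemic tert-butyl (4E)-3-acetoxy-2-methylidene-6-[(TBSO)methyl]hepta-4,6-dienoate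
Conditions: Ac2O, pyridine, DMAP (cat.), CH2Cl2, 0 °C
Reagents that add atoms: acetic anhydride, CC(=O)OC(C)=O
Why: Acetylation turns the allylic alcohol into a leaving group for π-allyl formation.

Step 5
Reactants: 7 racemic allylic acetate
Product: 8 tert-butyl (2E,4E)-2-[(pinB)methyl]-6-[(TBSO)methyl]hepta-2,4,6-trienoate (dienyl chain cis to CH2Bpin)
Conditions: B2pin2, Pd2(dba)3 (2.5 mol %), toluene, 50 °C
Reagents that add atoms: bis(pinacolato)diboron, CC1(C)OB(OC1(C)C)B1OC(C)(C)C(C)(C)O1
Why: Allylic borylation of a Morita–Baylis–Hillman acetate catalysed by zerovalent palladium: boron goes to the unhindered CH2 terminus of the π-allyl complex, and the conjugated trisubstituted alkene should form with the dienyl group trans to the ester, that is cis to CH2Bpin.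

Step 6
Reactants: 8 allylboronate; 9 chloroacetaldehyde
Product: 11 tert-butyl (3S,4E)-3-[(1R)-2-chloro-1-hydroxyethyl]-2-methylidene-6-[(TBSO)methyl]hepta-4,6-dienoate (syn chlorohydrin), via O-boryl ether 10 (not isolated)
Conditions: (R)-TRIP (10 mol %), 4 Å MS, toluene, −20 °C to rt; then H2O
Reagents that add atoms: none
Why: Chiral-phosphoric-acid-catalysed allylboration through a closed chair: the cis relation of dienyl group and CH2B gives the syn C1/C2 pair, and the (R)-catalyst is expected, by analogy with simple aldehydes, to direct attack to the Re face of the aldehyde and so fix the absolute configuration of C1 and C2.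

Step 7
Reactants: 11 syn chlorohydrin; 12 acryloyl chloride
Product: 13 tert-butyl (3S,4E)-3-[(1R)-1-(acryloyloxy)-2-chloroethyl]-2-methylidene-6-[(TBSO)methyl]hepta-4,6-dienoate
Conditions: Et3N, DMAP (cat.), CH2Cl2, −20 °C
Reagents that add atoms: none
Why: O-Acylation with an acid chloride installs the dienophile, whose three carbons become C4, C4a and C5; the stereocentres are untouched.

Step 8
Reactants: 13 acrylate triene
Product: 15 trans-fused δ-lactone (3-oxa analogue of ring A: O in place of C3, C4 as lactone carbonyl, CH2Cl on C2 and tert-butyl acrylate on C1 both equatorial, ring B complete), via cis-fused lactone 14 (not isolated)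
Conditions: toluene (0.01 M), BHT, sealed tube, 170 °C; then DBU (0.2 equiv), rt
Reagents that add atoms: none
Why: Ester-tethered intramolecular Diels–Alder reaction of the 1,7,9-decatriene type: with H-1 eclipsing the diene, the tether can reach only the diene face anti to the C1 acrylate, which sets C8a, and DBU equilibrates the α-carbonyl centre C4a so that endo and exo adducts should converge on the all-equatorial trans-fused lactone.

Step 9
Reactants: 15 trans-fused δ-lactone
Product: 16 lactol (C4 hemiacetal, both anomers)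
Conditions: i-Bu2AlH (1.1 equiv), CH2Cl2, −78 °C; aq. potassium sodium tartrate
Reagents that add atoms: none
Why: Partial reduction of a lactone: the tetrahedral aluminium hemiacetal survives at −78 °C, and the hindered, conjugated tert-butyl ester reacts far more slowly than the δ-lactone.

Step 10
Reactants: 16 lactol; 17 dimethyl (1-diazo-2-oxopropyl)phosphonate
Product: 19 alkynyl epoxide (ring B with ethynyl on C4a trans to the C8a side chain; C1 bears the tert-butyl acrylate and the C2–C3 oxirane), via alkynyl chlorohydrin 18 (not isolated)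
Conditions: K2CO3, MeOH, 0 °C to rt
Reagents that add atoms: none
Why: Ohira–Bestmann homologation of the open hydroxy-aldehyde form should give the terminal alkyne with C4a kept in its more stable trans arrangement, and the same base lets the freed C2 alkoxide displace chloride (Williamson-type epoxide closure with retention at C2).

Step 11
Reactants: 19 alkynyl epoxide
Product: 21 silyl enol ether (C3H2=C2(OTBS)– on C1, ethynyl on C4a), via iodo silyl ether 20 (not isolated)
Conditions: TBSCl, NaI, MeCN, rt, then 19 at −40 °C; then DBU, 60 °C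
Reagents that add atoms: tert-butyldimethylsilyl chloride, C[Si](C)(Cl)C(C)(C)C
Why: The silyl iodide opens the terminal epoxide at the primary carbon C3 (SN2), and E2 dehydroiodination, for which C2–H is the only β-hydrogen, should give the silyl enol ether regiospecifically towards C3 without passing through the enolisable ketone; the C2 stereocentre has served as tether anchor and is deliberately flattened.

Step 12
Reactants: 21 silyl enol ether
Product: 22 tert-butyl 2-[(1S,4aS,8aS)-7-[(TBSO)methyl]-4-methylidene-2-oxo-1,2,3,4,4a,5,6,8a-octahydronaphthalen-1-yl]prop-2-enoate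
Conditions: Ph3PAuCl (10 mol %), AgBF4 (10 mol %), CH2Cl2/MeOH 10:1, rt to 40 °C
Reagents that add atoms: none
Why: Ph3PAu+ (monovalent gold) binds the terminal alkyne as a π-acid, the nucleophilic CH2 terminus C3 of the silyl enol ether attacks the internal alkyne carbon C4 anti to gold, and methanol takes the silyl group from the silyloxocarbenium ion and protonates the alkenyl–gold bond, which releases the ketone with the C4 exocyclic methylene. The closest known reaction type is the gold-catalysed Conia-ene-type carbocyclisation of silyl enol ethers onto alkynes. Ring A closes in the 6-exo-dig mode through a chair in which the C1 side chain and the ring-B bonds stay equatorial, so a trans-decalin should result. No new stereocentre is formed: C1, C4a and C8a are carried through unchanged because the medium is neither basic nor strongly acidic and the enol ether is regiodefined away from C1. The step needs chemoselectivity among four π-nucleophiles and Markovnikov regioselectivity at the alkyne. The silyl enol ether is by far the most electron-rich alkene, the acrylate is electron-poor, the ring-B alkene cannot reach the linear alkyne without forming a strained bridged cation, and a terminal alkyne is attacked at its internal carbon.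

Step 13
Reactants: 22 ketone
Product: 23 tert-butyl 2-[(1S,2S,4aS,8aS)-2-hydroxy-7-[(TBSO)methyl]-4-methylidene-1,2,3,4,4a,5,6,8a-octahydronaphthalen-1-yl]prop-2-enoate (axial C2 alcohol)
Conditions: LiBH(s-Bu)3 (1.05 equiv), THF, −78 °C; pH 7 buffer at −78 °C
Reagents that add atoms: none
Why: Reduction of a 2-substituted cyclohexanone with a bulky trialkylborohydride: hydride comes from the equatorial side, so the C2 alcohol should be axial and cis to the equatorial C1 side chain, and at −78 °C the ketone outruns conjugate reduction of the hindered tert-butyl acrylate.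

Step 14
Reactants: 24 (tert-butyldimethylsilyloxy)acetaldehyde; 25 1,1,1,3,3,3-hexafluoropropan-2-yl acrylate
Product: 26 1,1,1,3,3,3-hexafluoropropan-2-yl (3S)-3-hydroxy-2-methylidene-4-(TBSO)butanoate
Conditions: β-isocupreidine (10 mol %), DMF, −55 °C
Reagents that add atoms: none
Why: Asymmetric Morita–Baylis–Hillman reaction: the quinidine-derived bifunctional amine adds to the activated acrylate and its phenol steers the proton transfer of one diastereomeric aldolate, which should set the (S)-carbinol of the side chain.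

Step 15
Reactants: 26 side-chain hydroxy ester
Product: 27 1,1,1,3,3,3-hexafluoropropan-2-yl (3S)-3,4-bis(TBSO)-2-methylidenebutanoate
Conditions: TBSOTf, 2,6-lutidine, CH2Cl2, −78 to 0 °C
Reagents that add atoms: tert-butyldimethylsilyl triflate, CC(C)(C)[Si](C)(C)OS(=O)(=O)C(F)(F)F
Why: Silylation of the secondary allylic alcohol with a silyl triflate under lutidine buffering; the carbinol C–O bond is not touched, so the configuration is kept.

Step 16
Reactants: 27 bis-silyl ester
Product: 28 (3S)-3,4-bis(TBSO)-2-methylidenebutanoic acid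
Conditions: LiOH, THF/H2O, 0 °C; then aq. HCl to pH 4
Reagents that add atoms: lithium hydroxide, [Li+].[OH-]
Why: Saponification of an activated ester: the fluorinated alkoxide is a good leaving group, so acyl–oxygen cleavage should be fast at 0 °C without touching the silyl ethers or the stereocentre.

Step 17
Reactants: 23 axial C2 alcohol; 28 side-chain acid
Product: 30 fully protected target (tert-butyl ester, three TBS ethers), via mixed anhydride 29 (not isolated)
Conditions: 28, 2,4,6-trichlorobenzoyl chloride, Et3N, toluene, rt; then 23, DMAP, toluene, rt to 40 °C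
Reagents that add atoms: none
Why: Yamaguchi esterification: DMAP attacks the mixed anhydride at the less hindered acyl group and the acylpyridinium ion acylates the hindered axial C2 alcohol, with retention at C2 and at the side-chain carbinol.

Step 18
Reactants: 30 fully protected target
Product: 32 CNP0460913.1, 2-[(1S,2S,4aS,8aS)-2-{[(3S)-3,4-dihydroxy-2-methylidenebutanoyl]oxy}-7-(hydroxymethyl)-4-methylidene-1,2,3,4,4a,5,6,8a-octahydronaphthalen-1-yl]prop-2-enoic acid, via trimethylsilyl ester 31 (not isolated)
Conditions: TMSOTf, 2,6-lutidine, CH2Cl2, 0 °C; then HF·pyridine, THF, 0 °C to rt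
Reagents that add atoms: none
Why: Silyl-triflate-mediated cleavage of the tert-butyl ester (loss of isobutene under lutidine buffering, so no free acid can move the C4 methylene) followed by fluoride-driven desilylation in a mildly acidic medium, in which the base-labile dihydroxy ester should not lactonise; no stereocentre is touched.

Compound list
1 | 2-bromoprop-2-en-1-ol | C=C(Br)CO | starting material
2 | (2-bromoallyloxy)(tert-butyl)dimethylsilane | C=C(Br)CO[Si](C)(C)C(C)(C)C | intermediate
3 | acrolein | C=CC=O | starting material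
4 | (2E)-4-[(TBSO)methyl]penta-2,4-dienal | O=C/C=C/C(=C)CO[Si](C)(C)C(C)(C)C | intermediate
5 | tert-butyl acrylate | C=CC(=O)OC(C)(C)C | starting material
6 | racemic tert-butyl (4E)-3-hydroxy-2-methylidene-6-[(TBSO)methyl]hepta-4,6-dienoate | OC(/C=C/C(=C)CO[Si](C)(C)C(C)(C)C)C(=C)C(=O)OC(C)(C)C | intermediate
7 | racemic tert-butyl (4E)-3-acetoxy-2-methylidene-6-[(TBSO)methyl]hepta-4,6-dienoate | CC(=O)OC(/C=C/C(=C)CO[Si](C)(C)C(C)(C)C)C(=C)C(=O)OC(C)(C)C | intermediate
8 | tert-butyl (2E,4E)-2-[(pinB)methyl]-6-[(TBSO)methyl]hepta-2,4,6-trienoate | CC1(C)OB(C/C(C(=O)OC(C)(C)C)=C\C=C\C(=C)CO[Si](C)(C)C(C)(C)C)OC1(C)C | intermediate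
9 | chloroacetaldehyde | ClCC=O | starting material
10 | O-(pinacolatoboryl) ether of 11 | CC1(C)OB(O[C@@H](CCl)[C@@H](/C=C/C(=C)CO[Si](C)(C)C(C)(C)C)C(=C)C(=O)OC(C)(C)C)OC1(C)C | intermediate
11 | tert-butyl (3S,4E)-3-[(1R)-2-chloro-1-hydroxyethyl]-2-methylidene-6-[(TBSO)methyl]hepta-4,6-dienoate | O[C@@H](CCl)[C@@H](/C=C/C(=C)CO[Si](C)(C)C(C)(C)C)C(=C)C(=O)OC(C)(C)C | intermediate
12 | acryloyl chloride | C=CC(=O)Cl | starting material
13 | tert-butyl (3S,4E)-3-[(1R)-1-(acryloyloxy)-2-chloroethyl]-2-methylidene-6-[(TBSO)methyl]hepta-4,6-dienoate | C=CC(=O)O[C@@H](CCl)[C@@H](/C=C/C(=C)CO[Si](C)(C)C(C)(C)C)C(=C)C(=O)OC(C)(C)C | intermediate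
14 | cis-fused δ-lactone, C4a epimer of 15 | C=C(C(=O)OC(C)(C)C)[C@@H]1[C@H]2C=C(CO[Si](C)(C)C(C)(C)C)CC[C@H]2C(=O)O[C@H]1CCl | intermediate
15 | trans-fused δ-lactone (O in place of C3; C1, C2, C4a, C8a configured as in 32) | C=C(C(=O)OC(C)(C)C)[C@@H]1[C@H]2C=C(CO[Si](C)(C)C(C)(C)C)CC[C@@H]2C(=O)O[C@H]1CCl | intermediate
16 | lactol of 15 (C4 hemiacetal, both anomers) | C=C(C(=O)OC(C)(C)C)[C@@H]1[C@H]2C=C(CO[Si](C)(C)C(C)(C)C)CC[C@@H]2C(O)O[C@H]1CCl | intermediate
17 | dimethyl (1-diazo-2-oxopropyl)phosphonate | CC(=O)C(=[N+]=[N-])P(=O)(OC)OC | starting material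
18 | alkynyl chlorohydrin (ethynyl on C4a, free C2 hydroxyl, C3 chloride) | C=C(C(=O)OC(C)(C)C)[C@H]([C@H]1C=C(CO[Si](C)(C)C(C)(C)C)CC[C@@H]1C#C)[C@H](CCl)O | intermediate
19 | alkynyl epoxide (C2–C3 oxirane; C1, C2, C4a, C8a as in 32) | C=C(C(=O)OC(C)(C)C)[C@H]([C@H]1C=C(CO[Si](C)(C)C(C)(C)C)CC[C@@H]1C#C)[C@@H]2CO2 | intermediate
20 | iodo silyl ether (C2 OTBS, C3 iodide) | C=C(C(=O)OC(C)(C)C)[C@H]([C@H]1C=C(CO[Si](C)(C)C(C)(C)C)CC[C@@H]1C#C)[C@H](CI)O[Si](C)(C)C(C)(C)C | intermediate
21 | silyl enol ether C3H2=C2(OTBS) with ethynyl on C4a (C1, C4a, C8a as in 32) | C=C(C(=O)OC(C)(C)C)[C@H]([C@H]1C=C(CO[Si](C)(C)C(C)(C)C)CC[C@@H]1C#C)C(=C)O[Si](C)(C)C(C)(C)C | intermediate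
22 | tert-butyl 2-[(1S,4aS,8aS)-7-[(TBSO)methyl]-4-methylidene-2-oxo-octahydronaphthalen-1-yl]prop-2-enoate | C=C(C(=O)OC(C)(C)C)[C@@H]1[C@H]2C=C(CO[Si](C)(C)C(C)(C)C)CC[C@@H]2C(=C)CC1=O | intermediate
23 | tert-butyl 2-[(1S,2S,4aS,8aS)-2-hydroxy-7-[(TBSO)methyl]-4-methylidene-octahydronaphthalen-1-yl]prop-2-enoate | C=C(C(=O)OC(C)(C)C)[C@@H]1[C@H]2C=C(CO[Si](C)(C)C(C)(C)C)CC[C@@H]2C(=C)C[C@@H]1O | intermediate
24 | (tert-butyldimethylsilyloxy)acetaldehyde | O=CCO[Si](C)(C)C(C)(C)C | starting material
25 | 1,1,1,3,3,3-hexafluoropropan-2-yl acrylate | C=CC(=O)OC(C(F)(F)F)C(F)(F)F | starting material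
26 | 1,1,1,3,3,3-hexafluoropropan-2-yl (3S)-3-hydroxy-2-methylidene-4-(TBSO)butanoate | C=C(C(=O)OC(C(F)(F)F)C(F)(F)F)[C@H](O)CO[Si](C)(C)C(C)(C)C | intermediate
27 | 1,1,1,3,3,3-hexafluoropropan-2-yl (3S)-3,4-bis(TBSO)-2-methylidenebutanoate | C=C(C(=O)OC(C(F)(F)F)C(F)(F)F)[C@H](O[Si](C)(C)C(C)(C)C)CO[Si](C)(C)C(C)(C)C | intermediate
28 | (3S)-3,4-bis(TBSO)-2-methylidenebutanoic acid | C=C(C(=O)O)[C@H](O[Si](C)(C)C(C)(C)C)CO[Si](C)(C)C(C)(C)C | intermediate
29 | mixed anhydride of 28 with 2,4,6-trichlorobenzoic acid | C=C(C(=O)OC(=O)c1c(Cl)cc(Cl)cc1Cl)[C@H](O[Si](C)(C)C(C)(C)C)CO[Si](C)(C)C(C)(C)C | intermediate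
30 | fully protected target (tert-butyl ester, three TBS ethers) | C=C(C(=O)OC(C)(C)C)[C@@H]1[C@H]2C=C(CO[Si](C)(C)C(C)(C)C)CC[C@@H]2C(=C)C[C@@H]1OC(=O)C(=C)[C@H](O[Si](C)(C)C(C)(C)C)CO[Si](C)(C)C(C)(C)C | intermediate
31 | trimethylsilyl ester of the tris-TBS acid | C=C(C(=O)O[Si](C)(C)C)[C@@H]1[C@H]2C=C(CO[Si](C)(C)C(C)(C)C)CC[C@@H]2C(=C)C[C@@H]1OC(=O)C(=C)[C@H](O[Si](C)(C)C(C)(C)C)CO[Si](C)(C)C(C)(C)C | intermediate
32 | CNP0460913.1 | C=C(C(=O)O)[C@@H]1[C@H]2C=C(CO)CC[C@@H]2C(=C)C[C@@H]1OC(=O)C(=C)[C@H](O)CO | target

Total step count: 18. Longest linear sequence: 15 steps (steps 1 to 13, then 17 and 18, from 2-bromoprop-2-en-1-ol).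

Steps most likely to fail

**Step 12.** Protodesilylation of the silyl enol ether by methanol may outrun the 6-exo-dig attack. The methyl ketone set free would then let the acrylate alkene, or after closure the C4 methylene, drift into conjugation. The fallback replaces the redox-neutral closure on an alkyne by an oxidative closure on an alkene. It sets out from lactol 16 and comes back at ketone 22.
- Wittig methylenation of 16 (Ph3PCH3Br, KOt-Bu, THF) should give the vinyl epoxide F1, once the liberated C2 alkoxide has displaced chloride in the same flask.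
- t-BuMe2SiI then opens it at C3 to the vinyl iodo silyl ether F2, and DBU eliminates HI to the vinyl silyl enol ether F3.
- Pd(OAc)2 in DMSO under O2 (cycloalkenylation of the Saegusa type) should then give 22. The divalent-palladium enolate adds 6-exo to the vinyl group and forms C3–C4, and β-hydride elimination of H-4 writes the methylene.

**Step 8.** The ester tether may populate the reactive conformer too poorly, so that polymerisation or thermal loss of the tert-butyl group overtakes the cycloaddition. Facial selectivity at the diene may also be poor. The fallback gives up the tether and uses catalyst control in an intermolecular reaction. It sets out from chlorohydrin 11 and comes back at silyl enol ether 21.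
- TBSOTf and 2,6-lutidine give the chlorohydrin TBS ether F4.
- A Diels–Alder reaction with acrolein 3 is run under iminium catalysis by 5-benzyl-2,2,3-trimethylimidazolidin-4-one hydrochloride, using the antipode that delivers the C8a configuration of 15. It should give the endo adduct, the cis aldehyde F5.
- K2CO3 in MeOH epimerises C4a to the trans aldehyde F6, and reagent 17 in the same medium gives the alkynyl chloro silyl ether F7.
- E2 loss of HCl with KOt-Bu in THF should give 21, with the TBS group already on the enol oxygen.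

**Step 6.** The ester-deactivated pinacol boronate may react too slowly under the weak chiral acid. An uncatalysed background addition would then erode the facial selectivity at the aldehyde. The fallback moves the source of chirality onto boron and raises the reactivity of the reagent. It sets out from alcohol 6 and comes back at chlorohydrin 11.
- Direct borylation of 6 with B2(OH)4 (H2PdCl4, 5 mol %, DMSO/H2O) should give the allylboronic acid F8.
- Condensation with diisopropyl tartrate over MgSO4 gives the tartrate allylboronate F9. Whichever tartrate antipode leads to 11 is taken.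
- Its uncatalysed addition to 9 in toluene at −78 °C over 4 Å MS, through the same closed chair, should give 11 after aqueous work-up.

Further compounds
F1 | step 12 | vinyl epoxide (vinyl on C4a, C2–C3 oxirane) | C=C(C(=O)OC(C)(C)C)[C@H]([C@H]1C=C(CO[Si](C)(C)C(C)(C)C)CC[C@@H]1C=C)[C@@H]2CO2
F2 | step 12 | vinyl iodo silyl ether (C2 OTBS, C3 iodide) | C=C(C(=O)OC(C)(C)C)[C@H]([C@H]1C=C(CO[Si](C)(C)C(C)(C)C)CC[C@@H]1C=C)[C@H](CI)O[Si](C)(C)C(C)(C)C
F3 | step 12 | vinyl silyl enol ether | C=C(C(=O)OC(C)(C)C)[C@H]([C@H]1C=C(CO[Si](C)(C)C(C)(C)C)CC[C@@H]1C=C)C(=C)O[Si](C)(C)C(C)(C)C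
F4 | step 8 | chlorohydrin TBS ether | CC(C)(C)[Si](C)(C)O[C@@H](CCl)[C@@H](/C=C/C(=C)CO[Si](C)(C)C(C)(C)C)C(=C)C(=O)OC(C)(C)C
F5 | step 8 | cis aldehyde (endo adduct) | C=C(C(=O)OC(C)(C)C)[C@H]([C@H]1C=C(CO[Si](C)(C)C(C)(C)C)CC[C@H]1C=O)[C@H](CCl)O[Si](C)(C)C(C)(C)C
F6 | step 8 | trans aldehyde | C=C(C(=O)OC(C)(C)C)[C@H]([C@H]1C=C(CO[Si](C)(C)C(C)(C)C)CC[C@@H]1C=O)[C@H](CCl)O[Si](C)(C)C(C)(C)C
F7 | step 8 | alkynyl chloro silyl ether | C=C(C(=O)OC(C)(C)C)[C@H]([C@H]1C=C(CO[Si](C)(C)C(C)(C)C)CC[C@@H]1C#C)[C@H](CCl)O[Si](C)(C)C(C)(C)C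
F8 | step 6 | allylboronic acid | OB(O)C/C(C(=O)OC(C)(C)C)=C\C=C\C(=C)CO[Si](C)(C)C(C)(C)C
F9 | step 6 | tartrate allylboronate (the structure does not show the hand of the tartrate) | CC(C)OC(=O)C1OB(C/C(C(=O)OC(C)(C)C)=C\C=C\C(=C)CO[Si](C)(C)C(C)(C)C)OC1C(=O)OC(C)C
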